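**The pitfall.** In a dosed flask it is easy to take the run's end as the time its monomer has reacted. In cedar the free monomer goes in evenly over 16.0 h and the run ends at 20 h, so a portion stays 12.0 h on average.

| flask | free monomer | transfer agent | initiator | remark | time |
|---|---|---|---|---|---|
| spring | 0.20 M | 0.020 M | 1 mM | run made earlier |  |
| summer | 0.13 M | 0.020 M | 1 mM | run made earlier |  |
| midnight | 0.30 M | 0.020 M | 1 mM | run made earlier |  |
| larch | 0.20 M | 0.0200 M | 1.0 mM | a closed flask charged with all of it at once and left for 20 h | 20 h |
| oak | 0.20 M | 0.0200 M | 1.0 mM | one stirred flow tank at steady state, fed with the mixture as stated, mean residence time 20 h |  |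
| cedar | 0.20 M (fed, over 16.0 h) | 0.0200 M | 1.0 mM | all but free monomer at the start; free monomer goes in evenly over 16.0 h, the run ends at 20 h | 20 h |

| run | time / h | monomer in chains / % | free monomer / % |
|---|---|---|---|
| spring | 1.00 | 3.2 | 96.8 |
| spring | 1.50 | 4.2 | 94.4 |
| spring | 2.50 | 12.6 | 89.4 |
| spring | 4.00 | 17.3 | 84.3 |
| spring | 8.00 | 32.9 | 71.3 |
| spring | 12.0 | 41.6 | 59.7 |
| summer | 1.50 | 5.1 | 95.0 |
| summer | 5.00 | 19.4 | 80.3 |
| summer | 8.00 | 27.5 | 70.5 |
| summer | 12.0 | 38.9 | 60.2 |
| summer | 20.0 | 57.4 | 45.4 |
| summer | 25.0 | 62.3 | 38.2 |
| midnight | 4.00 | 17.2 | 84.3 |
| midnight | 8.00 | 29.5 | 67.9 |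
| midnight | 12.0 | 43.5 | 57.5 |
| midnight | 15.0 | 47.3 | 51.0 |
| midnight | 20.0 | 56.0 | 43.5 |
| midnight | 25.0 | 64.5 | 36.3 |

(each reading ± 1 percentage point)

- the stated concentrations are those of everything mixed, before any reaction; amounts are the same in each set-up
- steps that have been proposed: free monomer + initiator -> living end + monomer in chains; free monomer + living end -> monomer in chains + living end; living end + transfer agent -> dead chain; 2 initiator -> spent initiator A; initiator + monomer in chains -> spent initiator B
- the feed brings no volume worth counting
- the earlier runs were made in a closed, stirred flask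

* the set-up with the highest amount of monomer in chains at the outlet or at the end, in percent of the free monomer put in ("none" if the first two lie within 2 percentage points) (larch / oak / cedar / none)
* amount of monomer in chains at the outlet or at the end, in percent of the free monomer put in, larch
* amount of monomer in chains at the outlet or at the end, in percent of the free monomer put in, oak
* amount of monomer in chains at the outlet or at the end, in percent of the free monomer put in, cedar

**What must be known.** My yardstick is the exposure, the pseudo-first-order constant of free monomer times the mean stay. I take the symmetric case as zero: cedar's monomer meets as many living ends as in a closed flask. The stay is set by the recipe, so it carries no error. The monomer level hardly matters: at 12.0 h the free monomer left runs from 60.2% in summer to 57.5% in midnight. The share of initiator that becomes living ends matters far more. A share of 0.5 would cut the answer by 18 percentage points, and these runs cannot show it for a flask starting without free monomer.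

**My reckoning.** Spring's 59.7% at 12.0 h gives a constant of 0.0430 h⁻¹ for 1 mM of initiator, so the exposure, that constant times the stay, is 0.516. That puts cedar's full-ends mark at 40.3%, and I expect cedar at or below it.

**The forecast.** It says larch 56%, oak 43%, cedar 36% (range 28% to 40%), best larch, with cedar “possibly less if starved initiator is wasted”.

**The result.** The flasks give larch 56.4%, oak 42.2% and cedar 27.8%, so the best is larch. Cedar's 72.2% of free monomer means an exposure of 0.326, which is 0.631 of my yardstick. In cedar at 20.0 h, living ends plus dead chains hold 65.4% of the initiator charge, and spent initiator A holds 34.5%.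

    free monomer + initiator → living end + monomer in chains (k = 0.00310 M⁻¹ s⁻¹)
    free monomer + living end → monomer in chains + living end, rate k2*[living end]*[free monomer] (k = 0.0150 M⁻¹ s⁻¹)
    living end + transfer agent → dead chain (kL = 2.90 × 10⁻⁴ M⁻¹ s⁻¹)
    2 initiator → spent initiator A (k = 0.0320 M⁻¹ s⁻¹)
    initiator + monomer in chains → spent initiator B (k = 5.90 × 10⁻⁵ M⁻¹ s⁻¹)

**Second flask.** Cedar's neighbour with 0.0025 M of initiator keeps the stay of 12.0 h, but the constant scales with the living ends, so with full ends its exposure is 1.29 and its full-ends mark 72.5%. That neighbour gives 41.5%, an exposure of 0.537, which is 0.416 of its yardstick.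

All runs are calculated on assumed constants; the scatter is artificial.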